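The tridepside is cut at its two aryl ester bonds, and the central ring B is traced back to an open tetraketide chain whose carboxyl end is masked in a 1,3-dioxin-4-one. A single amine-promoted aldol closes ring B by forming bond b1–b6 and aromatises it. The step exploits the orsellinate pattern of ring B (b1 carbonyl carbon, b2 OH, b4 acyloxy oxygen, b6 CH3): it delivers b2–O and the b1 carboxyl tied in one acetonide with b4–OH free, ready for two successive, different esterifications. The precursor is 2,2-dimethyl-1,3-dioxin-4-one bearing a 2,4-dioxopentyl chain at C6.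

Key step: step 3

Remarks on the chemistry
- Atom labels: ring A is the free-acid ring (a1 CO2H carbon, a2 OH, a4 ester oxygen, a6 CH3). Ring B is the middle ring (b1 ester carbonyl carbon, b2 OH, b4 acyloxy oxygen, b6 CH3). Ring C is the terminal acyl ring (c1 carbonyl carbon, c2 OH, c4 OH, c5 OH, c6 CH3).
- Ring C is a 2,4,5-trihydroxy-6-methylbenzoyl unit with three hydroxyls, one more than an orcinol-derived unit carries. It is therefore built from 2,4-dihydroxy-6-methylbenzaldehyde: a Baeyer–Villiger oxidation installs the c5 oxygen and a formylation then brings back the c1 carbon.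
- Ring A enters as benzyl orsellinate, so that its acid is masked and only the non-chelated a4–OH is nucleophilic. All four benzyl groups are removed in the last step.
- The second acetyl unit of the precursor is delivered as a Weinreb amide, so that the acidic 1,3-diketone is released only on quench. Compound 5 is drawn as the triketo tautomer and should be used promptly and kept cold, since it is largely enolised and labile.

Step 1
Reactants: 1 2,2,6-trimethyl-4H-1,3-dioxin-4-one; 2 1-acetylimidazole
Product: 3 2,2-dimethyl-6-(2-oxopropyl)-4H-1,3-dioxin-4-one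
Conditions: LiN(SiMe3)2 (2.0 equiv), THF, −78 °C; then 2, −78 → −20 °C; 1 M HCl
Reagents that add atoms: 1-acetylimidazole (compound 2), CC(=O)n1ccnc1
Why: Kinetic deprotonation of the C6 methyl gives the lithium dienolate, which undergoes vinylogous Claisen C-acylation at its terminal carbon by the acyl imidazole, the second equivalent of base holding the more acidic keto-dioxinone as its enolate until the quench.

Step 2
Reactants: 3 2,2-dimethyl-6-(2-oxopropyl)-4H-1,3-dioxin-4-one; 4 N-methoxy-N-methylacetamide
Product: 5 6-(2,4-dioxopentyl)-2,2-dimethyl-4H-1,3-dioxin-4-one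
Conditions: LiN(iPr)2 (2.3 equiv), THF, −78 → −40 °C; then 4, −78 → −20 °C; 1 M HCl, 0 °C
Reagents that add atoms: N-methoxy-N-methylacetamide (compound 4), CC(=O)N(C)OC
Why: Double deprotonation gives a Weiler-type dianion whose more reactive terminal methyl carbon undergoes Claisen acylation by the Weinreb amide, the chelated tetrahedral adduct persisting until the acidic quench so that over-addition and proton return are avoided.

Step 3
Reactants: 5 6-(2,4-dioxopentyl)-2,2-dimethyl-4H-1,3-dioxin-4-one
Product: 7 7-hydroxy-2,2,5-trimethyl-4H-1,3-benzodioxin-4-one, via cyclic aldol adduct 6 (not isolated)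
Conditions: Et3N (2 equiv), CH2Cl2, rt; then 1 M HCl wash
Reagents that add atoms: none
Why: Triethylamine reversibly removes a proton from the C6 methylene to give a vinylogous ester enolate whose alpha carbon, dioxinone C5, adds to the terminal methyl ketone and forms bond b1–b6; carbinol 6 then loses water and the b4 ketone enolises to the phenol, aromaticity making the sequence irreversible. The closest known reaction type is the amine-promoted aldol aromatisation of 6-(2,4-dioxoalkyl)-1,3-dioxin-4-ones to resorcylate acetonides, a laboratory counterpart of orsellinate-type polyketide folding. Ring B closes in a Baldwin-favoured 6-exo-trig aldol mode, 6-(enolendo)-exo-trig with respect to the ring enol ether C5=C6, the C4–O enolate lying outside the new ring. The only new stereocentre is the transient carbinol carbon b6 of 6, formed without control as a racemate and erased by dehydration, so none has to be governed. The selectivity needed is aldol folding (C5 onto the ketone) rather than Claisen or lactone folding onto the carboxyl carbon: the carboxyl is locked in the heterocycle as a weakly electrophilic vinylogous carbonate pointing away from the chain, so the terminal ketone is the only electrophile within six-membered reach, and working at room temperature keeps the dioxinone from shedding acetone to an acyl ketene that would lactonise to a pyrone.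

Step 4
Reactants: 8 2,4-dihydroxy-6-methylbenzaldehyde
Product: 9 2,4-bis(benzyloxy)-6-methylbenzaldehyde
Conditions: BnBr (2.5 equiv), K2CO3, DMF, 60 °C
Reagents that add atoms: benzyl bromide, BrCc1ccccc1
Why: Williamson etherification of both phenoxides, warm DMF and excess bromide being used because the ortho hydroxyl is chelated to the aldehyde.

Step 5
Reactants: 9 2,4-bis(benzyloxy)-6-methylbenzaldehyde
Product: 11 2,4-bis(benzyloxy)-6-methylphenol, via aryl formate 10 (not isolated)
Conditions: mCPBA, CH2Cl2, 0 °C → rt; then K2CO3 (cat.), MeOH, rt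
Reagents that add atoms: mCPBA, O=C(OO)c1cccc(Cl)c1
Why: Baeyer–Villiger (Dakin-type) oxidation in which the electron-rich, doubly ortho-substituted aryl group migrates in preference to hydride, the resulting aryl formate being cleaved by mild methanolysis.

Step 6
Reactants: 11 2,4-bis(benzyloxy)-6-methylphenol
Product: 12 1,2,5-tris(benzyloxy)-3-methylbenzene
Conditions: BnBr (1.2 equiv), K2CO3, DMF, 50 °C
Reagents that add atoms: benzyl bromide, BrCc1ccccc1
Why: Williamson etherification of the flanked but acidic phenol completes uniform benzyl protection of the three ring C oxygens.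

Step 7
Reactants: 12 1,2,5-tris(benzyloxy)-3-methylbenzene
Product: 13 2,4,5-tris(benzyloxy)-6-methylbenzaldehyde
Conditions: POCl3, DMF, 0 → 70 °C; then H2O
Reagents that add atoms: N,N-dimethylformamide, CN(C)C=O; water, O
Why: Vilsmeier–Haack formylation should occur at the free position next to the methyl group, which is para to one benzyloxy group and ortho to another, as in 3,5-dialkoxytoluenes and 1,2,4-trialkoxybenzenes, and not at the more congested site between two benzyloxy groups.

Step 8
Reactants: 13 2,4,5-tris(benzyloxy)-6-methylbenzaldehyde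
Product: 14 2,4,5-tris(benzyloxy)-6-methylbenzoic acid
Conditions: NaClO2, NaH2PO4, 2-methyl-2-butene, tBuOH/THF/H2O, rt
Reagents that add atoms: sodium chlorite, [Na+].[O-]Cl=O
Why: Pinnick oxidation converts hindered, electron-rich benzaldehydes into the acids without touching benzyl ethers, the alkene trapping hypochlorous acid before it can chlorinate the ring.

Step 9
Reactants: 14 2,4,5-tris(benzyloxy)-6-methylbenzoic acid; 7 7-hydroxy-2,2,5-trimethyl-4H-1,3-benzodioxin-4-one
Product: 16 2,2,5-trimethyl-4-oxo-4H-1,3-benzodioxin-7-yl 2,4,5-tris(benzyloxy)-6-methylbenzoate, via acid chloride 15 (not isolated)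
Conditions: (COCl)2, cat. DMF, CH2Cl2, 0 °C → rt, evaporate; then 7, Et3N, cat. DMAP, CH2Cl2, 0 °C → rt
Reagents that add atoms: none
Why: The hindered aroyl chloride acylates the acidic, unhindered b4 phenol of 7 under DMAP nucleophilic catalysis (acid chloride esterification), while the acetonide keeps b2–O and the b1 carboxyl out of play.

Step 10
Reactants: 17 orsellinic acid (2,4-dihydroxy-6-methylbenzoic acid)
Product: 18 benzyl orsellinate (benzyl 2,4-dihydroxy-6-methylbenzoate)
Conditions: BnBr (1.05 equiv), KHCO3, DMF, rt
Reagents that add atoms: benzyl bromide, BrCc1ccccc1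
Why: Hydrogencarbonate deprotonates only the carboxylic acid, so SN2 O-alkylation of the carboxylate should give the benzyl ester with both phenols free.

Step 11
Reactants: 16 2,2,5-trimethyl-4-oxo-4H-1,3-benzodioxin-7-yl 2,4,5-tris(benzyloxy)-6-methylbenzoate; 18 benzyl orsellinate
Product: 20 benzyl 2-hydroxy-4-[(2-hydroxy-6-methyl-4-{[2,4,5-tris(benzyloxy)-6-methylbenzoyl]oxy}benzoyl)oxy]-6-methylbenzoate, via quinoketene 19 (not isolated)
Conditions: hν (300 nm), degassed CH2Cl2 (0.01 M), 18 (1.5 equiv), rt
Reagents that add atoms: none
Why: Excitation of the benzodioxinone triggers retro-hetero-Diels–Alder loss of acetone to a quinoketene that is captured by the free, non-chelated a4 hydroxyl of 18 (the photochemical benzodioxinone acylation of phenols, a known depside-forming reaction), the chelated a2 hydroxyl and the newly released b2 hydroxyl being too weakly nucleophilic to compete.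

Step 12
Reactants: 20 benzyl 2-hydroxy-4-[(2-hydroxy-6-methyl-4-{[2,4,5-tris(benzyloxy)-6-methylbenzoyl]oxy}benzoyl)oxy]-6-methylbenzoate
Product: 21 2-hydroxy-4-[(2-hydroxy-6-methyl-4-{[2,4,5-trihydroxy-6-methylbenzoyl]oxy}benzoyl)oxy]-6-methylbenzoic acid (CNP0248995.0)
Conditions: H2 (1 atm), 10% Pd/C, EtOAc/THF, rt; filtration and concentration under argon
Reagents that add atoms: none
Why: Catalytic hydrogenolysis over palladium should cleave the three benzyl ethers and the benzyl ester to toluene under neutral conditions that leave both aryl ester links intact.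

Compound list
1 | 2,2,6-trimethyl-4H-1,3-dioxin-4-one | CC1=CC(=O)OC(C)(C)O1 | starting material
2 | 1-acetylimidazole | CC(=O)n1ccnc1 | starting material
3 | 2,2-dimethyl-6-(2-oxopropyl)-4H-1,3-dioxin-4-one | CC(=O)CC1=CC(=O)OC(C)(C)O1 | intermediate
4 | N-methoxy-N-methylacetamide | CC(=O)N(C)OC | starting material
5 | 6-(2,4-dioxopentyl)-2,2-dimethyl-4H-1,3-dioxin-4-one | CC(=O)CC(=O)CC1=CC(=O)OC(C)(C)O1 | intermediate (key-step precursor)
6 | 5-hydroxy-2,2,5-trimethyl-5,6-dihydro-4H-1,3-benzodioxine-4,7(8H)-dione, racemic | CC1(O)CC(=O)CC2=C1C(=O)OC(C)(C)O2 | intermediate (not isolated)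
7 | 7-hydroxy-2,2,5-trimethyl-4H-1,3-benzodioxin-4-one | Cc1cc(O)cc2OC(C)(C)OC(=O)c12 | intermediate (key-step product)
8 | 2,4-dihydroxy-6-methylbenzaldehyde | Cc1cc(O)cc(O)c1C=O | starting material
9 | 2,4-bis(benzyloxy)-6-methylbenzaldehyde | Cc1cc(OCc2ccccc2)cc(OCc2ccccc2)c1C=O | intermediate
10 | 2,4-bis(benzyloxy)-6-methylphenyl formate | Cc1cc(OCc2ccccc2)cc(OCc2ccccc2)c1OC=O | intermediate (not isolated)
11 | 2,4-bis(benzyloxy)-6-methylphenol | Cc1cc(OCc2ccccc2)cc(OCc2ccccc2)c1O | intermediate
12 | 1,2,5-tris(benzyloxy)-3-methylbenzene | Cc1cc(OCc2ccccc2)cc(OCc2ccccc2)c1OCc1ccccc1 | intermediate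
13 | 2,4,5-tris(benzyloxy)-6-methylbenzaldehyde | Cc1c(OCc2ccccc2)c(OCc2ccccc2)cc(OCc2ccccc2)c1C=O | intermediate
14 | 2,4,5-tris(benzyloxy)-6-methylbenzoic acid | Cc1c(OCc2ccccc2)c(OCc2ccccc2)cc(OCc2ccccc2)c1C(=O)O | intermediate
15 | 2,4,5-tris(benzyloxy)-6-methylbenzoyl chloride | Cc1c(OCc2ccccc2)c(OCc2ccccc2)cc(OCc2ccccc2)c1C(Cl)=O | intermediate (not isolated)
16 | 2,2,5-trimethyl-4-oxo-4H-1,3-benzodioxin-7-yl 2,4,5-tris(benzyloxy)-6-methylbenzoate | Cc1cc(OC(=O)c2c(OCc3ccccc3)cc(OCc3ccccc3)c(OCc3ccccc3)c2C)cc2OC(C)(C)OC(=O)c12 | intermediate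
17 | orsellinic acid (2,4-dihydroxy-6-methylbenzoic acid) | Cc1cc(O)cc(O)c1C(=O)O | starting material
18 | benzyl orsellinate (benzyl 2,4-dihydroxy-6-methylbenzoate) | Cc1cc(O)cc(O)c1C(=O)OCc1ccccc1 | intermediate
19 | 5-methyl-3-oxo-4-(oxomethylidene)cyclohexa-1,5-dien-1-yl 2,4,5-tris(benzyloxy)-6-methylbenzoate (quinoketene) | O=C=C1C(=O)C=C(OC(=O)c2c(OCc3ccccc3)cc(OCc3ccccc3)c(OCc3ccccc3)c2C)C=C1C | intermediate (not isolated)
20 | benzyl 2-hydroxy-4-[(2-hydroxy-6-methyl-4-{[2,4,5-tris(benzyloxy)-6-methylbenzoyl]oxy}benzoyl)oxy]-6-methylbenzoate | Cc1cc(OC(=O)c2c(C)cc(OC(=O)c3c(OCc4ccccc4)cc(OCc4ccccc4)c(OCc4ccccc4)c3C)cc2O)cc(O)c1C(=O)OCc1ccccc1 | intermediate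
21 | 2-hydroxy-4-[(2-hydroxy-6-methyl-4-{[2,4,5-trihydroxy-6-methylbenzoyl]oxy}benzoyl)oxy]-6-methylbenzoic acid (CNP0248995.0) | Cc1cc(OC(=O)c2c(C)cc(OC(=O)c3c(O)cc(O)c(O)c3C)cc2O)cc(O)c1C(=O)O | target

Total step count: 12.
Longest linear sequence: 8 steps (steps 4, 5, 6, 7, 8, 9, 11 and 12, from compound 8). The ring B line from compound 1 runs over 6 steps (1, 2, 3, 9, 11, 12).

Steps most likely to fail

Step 11. Under 300 nm light the aryl ester already present in 16 may undergo photo-Fries scission, because its electron-rich aroyloxy chromophore absorbs at the irradiation wavelength. This would compete with acetone extrusion and cost the b4–O–CO link before the A–B ester forms. The fallback reverses the order of the two esterifications, so that the benzodioxinone is irradiated before any aryl ester exists and ring C is attached last by ground-state acylation. Setting out from 7, silylation (TBSCl, imidazole, DMF) should give 7-[(tert-butyldimethylsilyl)oxy]-2,2,5-trimethyl-4H-1,3-benzodioxin-4-one F1. Irradiation of F1 with 18 (300 nm, CH2Cl2) should give benzyl 4-({4-[(tert-butyldimethylsilyl)oxy]-2-hydroxy-6-methylbenzoyl}oxy)-2-hydroxy-6-methylbenzoate F2. Buffered desilylation (Bu4NF, AcOH, THF, 0 °C) should give benzyl 4-[(2,4-dihydroxy-6-methylbenzoyl)oxy]-2-hydroxy-6-methylbenzoate F3, in which b4–OH is the only phenol not chelated to an ester carbonyl. Acylation of that hydroxyl with acid chloride 15 (Et3N, DMAP, CH2Cl2, 0 °C) comes back to the route at 20.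

Step 3. The folding may stall at the carbinol stage, or be outrun by loss of acetone from the dioxinone and lactonisation of the resulting acyl ketene to a 4-hydroxy-2-pyrone, or the labile triketide may decompose before it cyclises. The fallback gives up the folding and takes ring B from an aromatic source. Setting out from 17, orsellinic acid is condensed with acetone (TFAA, TFA, 0 °C → rt), the standard acetonide formation of salicylic acids. This should tie b2–O and the carboxyl together while leaving b4–OH free, and it comes back to the route at 7 without any new compound.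

Step 2. Proton transfer from the amide methyl group or from diketone released early may quench the dianion, or acylation may take place on oxygen, so that conversion stalls and the labile product is hard to free from 3. The fallback replaces the Claisen acylation by aldol addition and oxidation. Setting out from 3, the same dianion (LiN(iPr)2, THF, −78 °C) is added to acetaldehyde to give racemic 6-(4-hydroxy-2-oxopentyl)-2,2-dimethyl-4H-1,3-dioxin-4-one F4. Oxidation of its secondary alcohol with Dess–Martin periodinane (CH2Cl2, rt) comes back to the route at 5.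

Further compounds
F1 | step 11 | 7-[(tert-butyldimethylsilyl)oxy]-2,2,5-trimethyl-4H-1,3-benzodioxin-4-one | Cc1cc(O[Si](C)(C)C(C)(C)C)cc2OC(C)(C)OC(=O)c12
F2 | step 11 | benzyl 4-({4-[(tert-butyldimethylsilyl)oxy]-2-hydroxy-6-methylbenzoyl}oxy)-2-hydroxy-6-methylbenzoate | Cc1cc(O[Si](C)(C)C(C)(C)C)cc(O)c1C(=O)Oc1cc(C)c(C(=O)OCc2ccccc2)c(O)c1
F3 | step 11 | benzyl 4-[(2,4-dihydroxy-6-methylbenzoyl)oxy]-2-hydroxy-6-methylbenzoate | Cc1cc(O)cc(O)c1C(=O)Oc1cc(C)c(C(=O)OCc2ccccc2)c(O)c1
F0 | step 3 | none | none
F4 | step 2 | 6-(4-hydroxy-2-oxopentyl)-2,2-dimethyl-4H-1,3-dioxin-4-one, racemic | CC(O)CC(=O)CC1=CC(=O)OC(C)(C)O1
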